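**Plan**

- Retrosynthesis: the two O–CH3 bonds at C2' and C5' are cut first (hydroquinone 16), then the C1'–C2' bond of ring B (back to cyclobutenone 13). Next come the chromone C2–vinyl bond (Stille coupling) and the carbinol–vinyl bond (vinyllithium plus dimethyl squarate); the C2–I bond and the pyranone ring lead back to an acetophenone.
- Enabling feature: ring B carries four adjacent oxygens on C2', C3', C4' and C5', a single C–H at C6', and chromone C2 on C1'. This is the pattern a dimethyl-squarate-derived 4-alkenyl-4-hydroxycyclobutenone delivers on thermal ring expansion.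
- Forward order: ring A is bought, ring C (the pyranone) is closed in step 3 and iodinated at C2. The squarate is stannylvinylated and joined to the chromone by Stille coupling; ring B is formed last in step 7 and then O-methylated twice.
- Stereochemistry: the target has no stereocentre. The carbinol centre of 12 and 13 is racemic and disappears on aromatization; the E alkene of the linker comes from the E-distannane, is retained through tin–lithium exchange and Stille coupling, and ends up inside ring B.

Key step: step 7

Assumption: CNP0482056.0 is taken as the achiral 5,7,8,2',3',4',5'-heptamethoxyflavone given by the SMILES; flavone numbering is used (ring A benzo ring, ring C pyranone, ring B the 2-aryl ring).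

**Step 1**
Reactants: 1 3,4,5-trimethoxyphenol
Product: 2 1,2,3,5-tetramethoxybenzene
Conditions: MeI, K2CO3, acetone, reflux
Reagents that add atoms: iodomethane, CI
Why: Williamson O-methylation of the only acidic group of an electron-rich phenol is routine and leaves two equivalent free ring positions for the next step.

**Step 2**
Reactants: 2 1,2,3,5-tetramethoxybenzene
Product: 4 1-(2-hydroxy-3,4,6-trimethoxyphenyl)ethanone, via 1-(2,3,4,6-tetramethoxyphenyl)ethanone 3 (not isolated)
Conditions: AcCl, AlCl3 (excess), Et2O, 0 °C to rt; aq. HCl work-up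
Reagents that add atoms: acetyl chloride, CC(=O)Cl
Why: Friedel–Crafts acylation at one of the two equivalent activated positions is followed by chelation-controlled ortho-demethylation, in which the carbonyl-bound aluminium cleaves the 2'-methoxy group (flanked by the acetyl and the 3'-methoxy group and twisted out of plane) in preference to the 6'-methoxy group.

**Step 3**
Reactants: 4 1-(2-hydroxy-3,4,6-trimethoxyphenyl)ethanone
Product: 6 5,7,8-trimethoxychromen-4-one, via (E)-3-(dimethylamino)-1-(2-hydroxy-3,4,6-trimethoxyphenyl)prop-2-en-1-one 5 (not isolated)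
Conditions: Me2NCH(OMe)2, 95 °C; concentrate; then conc. HCl, CH2Cl2, rt
Reagents that add atoms: N,N-dimethylformamide dimethyl acetal, COC(OC)N(C)C
Why: In this enaminone route to 2,3-unsubstituted chromones, the methyl ketone condenses with the amide acetal and acid then drives intramolecular oxa-Michael addition of the phenol with loss of dimethylamine, conditions the aryl methyl ethers tolerate.

**Step 4**
Reactants: 6 5,7,8-trimethoxychromen-4-one
Product: 8 2-iodo-5,7,8-trimethoxychromen-4-one, via chloro(5,7,8-trimethoxy-4-oxochromen-2-yl)zinc 7 (not isolated)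
Conditions: TMPZnCl·LiCl, THF, 25 °C; then I2, THF, 0 °C
Reagents that add atoms: iodine, II; TMPZnCl·LiCl, CC1(C)CCCC(C)(C)N1[Zn]Cl.[Li+].[Cl-] (zinc and chlorine of intermediate 7 only)
Why: Directed C–H zincation with the hindered zinc amide, run without an added Lewis acid, should remove the most acidic proton (C2–H, next to the ring oxygen and vinylogous to the carbonyl), and iodinolysis of the C–Zn bond gives the 2-iodide without opening the pyranone or metalating C6.

**Step 5**
Reactants: 9 (E)-1,2-bis(tributylstannyl)ethene; 10 dimethyl squarate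
Product: 12 racemic 4-hydroxy-2,3-dimethoxy-4-[(E)-2-(tributylstannyl)ethenyl]cyclobut-2-en-1-one, via (E)-2-(tributylstannyl)ethenyllithium 11 (not isolated)
Conditions: 9, n-BuLi (1 equiv), THF, −78 °C; then add to 10, THF, −78 °C; aq. NH4Cl quench at −78 °C
Reagents that add atoms: n-butyllithium, [Li]CCCC (lithium of intermediate 11 only)
Why: Tin–lithium exchange gives the vinyllithium with retention of the E geometry, and its 1,2-addition to one of the two equivalent carbonyls of the squarate stops at the monoadduct at −78 °C; the new carbinol centre forms as a racemate, which is of no consequence.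

**Step 6**
Reactants: 8 2-iodo-5,7,8-trimethoxychromen-4-one; 12 racemic 4-hydroxy-2,3-dimethoxy-4-[(E)-2-(tributylstannyl)ethenyl]cyclobut-2-en-1-one
Product: 13 racemic 2-[(E)-2-(1-hydroxy-2,3-dimethoxy-4-oxocyclobut-2-en-1-yl)ethenyl]-5,7,8-trimethoxychromen-4-one
Conditions: Pd2(dba)3 (cat.), AsPh3, CuI, DMF (degassed), 25 °C, dark
Reagents that add atoms: none
Why: In this Stille coupling the β-iodo enone adds oxidatively to zerovalent palladium at room temperature, and AsPh3/CuI-accelerated transmetalation of the vinylstannane proceeds with retention of the E geometry under neutral conditions, below the ring-opening temperature of the hydroxycyclobutenone.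

**Step 7**
Reactants: 13 racemic 2-[(E)-2-(1-hydroxy-2,3-dimethoxy-4-oxocyclobut-2-en-1-yl)ethenyl]-5,7,8-trimethoxychromen-4-one
Product: 16 2-(2,5-dihydroxy-3,4-dimethoxyphenyl)-5,7,8-trimethoxychromen-4-one, via (3Z,5E)-dienylketene 14 (not isolated), via 6-chromonylcyclohexa-2,4-dienone 15 (not isolated)
Conditions: toluene (degassed), 110 °C, Ar
Reagents that add atoms: none
Why: Thermal conrotatory four-electron opening of the cyclobutenone breaks the bond between the carbinol carbon and the carbonyl carbon and gives dienylketene 14, in which the donor hydroxyl has rotated outward and the alkenyl arm sits cis to the ketene. A six-electron electrocyclization then joins the ketene carbon (future C2') to the chromonyl-bearing alkene terminus (future C1'), closing ring B as a six-membered carbocycle (formal 6-endo mode) to give dienone 15. Enolization with loss of the C1' hydrogen aromatizes 15 to hydroquinone 16. The closest known reaction type is the thermal ring expansion of squarate-derived 4-alkenyl-4-hydroxycyclobutenones to tetraoxygenated hydroquinones. No stereocentre is created, since the carbinol centre becomes sp2 and the transient sp3 centre of 15 is lost on aromatization. The one selectivity required is the torquoselectivity of the ring opening, secured by the outward preference of the hydroxyl; the placement of the oxygens is fixed by connectivity, the squarate methoxy carbons becoming C3' and C4' and its carbonyl carbons C2' and C5'.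

**Step 8**
Reactants: 16 2-(2,5-dihydroxy-3,4-dimethoxyphenyl)-5,7,8-trimethoxychromen-4-one
Product: 17 2-(2,3,4,5-tetramethoxyphenyl)-5,7,8-trimethoxychromen-4-one (CNP0482056.0)
Conditions: crude 16, Me2SO4, K2CO3, acetone (degassed), reflux, Ar
Reagents that add atoms: dimethyl sulfate, COS(=O)(=O)OC
Why: Double Williamson O-methylation of the two phenols, carried out at once on the crude hydroquinone under argon, should outpace oxidation to the quinone and gives the heptamethyl ether.

**Compound list**

1 | 3,4,5-trimethoxyphenol | COc1cc(O)cc(OC)c1OC | starting material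
2 | 1,2,3,5-tetramethoxybenzene | COc1cc(OC)c(OC)c(OC)c1 | intermediate
3 | 1-(2,3,4,6-tetramethoxyphenyl)ethanone | CC(=O)c1c(OC)cc(OC)c(OC)c1OC | intermediate (not isolated)
4 | 1-(2-hydroxy-3,4,6-trimethoxyphenyl)ethanone | CC(=O)c1c(O)c(OC)c(OC)cc1OC | intermediate
5 | (E)-3-(dimethylamino)-1-(2-hydroxy-3,4,6-trimethoxyphenyl)prop-2-en-1-one | CN(C)/C=C/C(=O)c1c(O)c(OC)c(OC)cc1OC | intermediate (not isolated)
6 | 5,7,8-trimethoxychromen-4-one | O=c1ccoc2c(OC)c(OC)cc(OC)c12 | intermediate
7 | chloro(5,7,8-trimethoxy-4-oxochromen-2-yl)zinc (LiCl complex) | Cl[Zn]c1cc(=O)c2c(OC)cc(OC)c(OC)c2o1 | intermediate (not isolated)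
8 | 2-iodo-5,7,8-trimethoxychromen-4-one | Ic1cc(=O)c2c(OC)cc(OC)c(OC)c2o1 | intermediate
9 | (E)-1,2-bis(tributylstannyl)ethene | CCCC[Sn](CCCC)(CCCC)/C=C/[Sn](CCCC)(CCCC)CCCC | starting material
10 | dimethyl squarate (3,4-dimethoxycyclobut-3-ene-1,2-dione) | COC1=C(OC)C(=O)C1=O | starting material
11 | (E)-2-(tributylstannyl)ethenyllithium | [Li]/C=C/[Sn](CCCC)(CCCC)CCCC | intermediate (not isolated)
12 | racemic 4-hydroxy-2,3-dimethoxy-4-[(E)-2-(tributylstannyl)ethenyl]cyclobut-2-en-1-one | COC1=C(OC)C(O)(/C=C/[Sn](CCCC)(CCCC)CCCC)C1=O | intermediate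
13 | racemic 2-[(E)-2-(1-hydroxy-2,3-dimethoxy-4-oxocyclobut-2-en-1-yl)ethenyl]-5,7,8-trimethoxychromen-4-one | COC1=C(OC)C(O)(/C=C/c2cc(=O)c3c(OC)cc(OC)c(OC)c3o2)C1=O | intermediate
14 | (3Z,5E)-4-hydroxy-2,3-dimethoxy-6-(5,7,8-trimethoxy-4-oxochromen-2-yl)hexa-1,3,5-trien-1-one (dienylketene) | O=C=C(OC)/C(OC)=C(O)\C=C\c1cc(=O)c2c(OC)cc(OC)c(OC)c2o1 | intermediate (not isolated)
15 | racemic 4-hydroxy-2,3-dimethoxy-6-(5,7,8-trimethoxy-4-oxochromen-2-yl)cyclohexa-2,4-dien-1-one | COC1=C(OC)C(O)=CC(c2cc(=O)c3c(OC)cc(OC)c(OC)c3o2)C1=O | intermediate (not isolated)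
16 | 2-(2,5-dihydroxy-3,4-dimethoxyphenyl)-5,7,8-trimethoxychromen-4-one | COc1c(O)cc(-c2cc(=O)c3c(OC)cc(OC)c(OC)c3o2)c(O)c1OC | intermediate
17 | 2-(2,3,4,5-tetramethoxyphenyl)-5,7,8-trimethoxychromen-4-one (CNP0482056.0) | COc1cc(-c2cc(=O)c3c(OC)cc(OC)c(OC)c3o2)c(OC)c(OC)c1OC | target

**Step count and risks**

Total step count: 8. Longest linear sequence: 7 steps (steps 1, 2, 3, 4, 6, 7, 8); step 5 is a one-step side branch.

Steps most likely to fail:

Step 4. The metalation may go to the wrong site (carbonyl-directed deprotonation at C3, or at C6 between two methoxy groups), the pyranone may be opened by the amide base, or the iodide may be lost by addition–elimination at C2 during isolation. Fallback: setting out from 4, condensation with CS2 (t-BuOK, THF, 0 °C to rt, acid work-up) should give 4-hydroxy-5,7,8-trimethoxy-2H-chromene-2-thione F1. S-Methylation (MeI, K2CO3, acetone) gives 5,7,8-trimethoxy-2-(methylsulfanyl)chromen-4-one F2. Desulfitative Liebeskind–Srogl coupling of this vinylogous thioester with stannane 12 (Pd(PPh3)4, copper 3-methylsalicylate with monovalent copper, THF, 45 °C) rejoins the route at 13, bypassing iodide 8 and step 6.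

Step 6. Transmetalation of the stannane may be slow enough for protodestannylation or homocoupling to compete; the strained tertiary cyclobutenol may ring-open through a palladium alkoxide (β-carbon elimination) or thermally; adventitious nucleophiles may displace the iodide at C2. Fallback with reversed polarity: setting out from 12, iododestannylation (I2, CH2Cl2, 0 °C) should give, with retention of the alkene geometry, racemic 4-hydroxy-4-[(E)-2-iodoethenyl]-2,3-dimethoxycyclobut-2-en-1-one F3. Zinc reagent 7, generated from 6 as in step 4 and used in excess to allow for the free hydroxyl, is then coupled with F3 under Negishi conditions (Pd(PPh3)4, THF, 25 °C), returning to the route at 13.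

Step 7. The ketene may be trapped by its own hydroxyl (lactonization) if inward rotation of the hydroxyl competes, closure onto the electron-poor, chromone-conjugated alkene terminus may be sluggish, and the hydroquinone may oxidize in air during isolation. Fallback: setting out from 13, silylation (Et3SiOTf, 2,6-lutidine, CH2Cl2, −78 °C) gives racemic 2-[(E)-2-(2,3-dimethoxy-4-oxo-1-triethylsilyloxycyclobut-2-en-1-yl)ethenyl]-5,7,8-trimethoxychromen-4-one F4. The same ring expansion (toluene, 110 °C) now runs with a silyloxy group that rotates outward at least as reliably and cannot add to the ketene. It should give the air-stable monosilyl hydroquinone 2-[2-hydroxy-3,4-dimethoxy-5-(triethylsilyloxy)phenyl]-5,7,8-trimethoxychromen-4-one F5. Fluoride-mediated desilylative methylation (CsF, MeI, DMF, rt) converts both oxygens into methyl ethers and comes back to the route at 17.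

**Further compounds**

F1 | step 4 | 4-hydroxy-5,7,8-trimethoxy-2H-chromene-2-thione | S=c1cc(O)c2c(OC)cc(OC)c(OC)c2o1
F2 | step 4 | 5,7,8-trimethoxy-2-(methylsulfanyl)chromen-4-one | CSc1cc(=O)c2c(OC)cc(OC)c(OC)c2o1
F3 | step 6 | racemic 4-hydroxy-4-[(E)-2-iodoethenyl]-2,3-dimethoxycyclobut-2-en-1-one | COC1=C(OC)C(O)(/C=C/I)C1=O
F4 | step 7 | racemic 2-[(E)-2-(2,3-dimethoxy-4-oxo-1-triethylsilyloxycyclobut-2-en-1-yl)ethenyl]-5,7,8-trimethoxychromen-4-one | CC[Si](CC)(CC)OC1(/C=C/c2cc(=O)c3c(OC)cc(OC)c(OC)c3o2)C(OC)=C(OC)C1=O
F5 | step 7 | 2-[2-hydroxy-3,4-dimethoxy-5-(triethylsilyloxy)phenyl]-5,7,8-trimethoxychromen-4-one | CC[Si](CC)(CC)Oc1cc(-c2cc(=O)c3c(OC)cc(OC)c(OC)c3o2)c(O)c(OC)c1OC
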